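## Retrosynthetic overview

1. In ring A the acetyl-bearing C1 and the chain-bearing C6 are neighbours, so they map onto the two sp carbons of a conjugated ynone. C2–C5, oxygenated at C2 and C4, map onto an acetoacetate-derived 1,1-dimethoxy-3-silyloxybutadiene.
2. Last disconnection: the C2 hydroxyl is unmasked from a C2 methyl ether with BCl3, helped by chelation to the acetyl oxygen.
3. Key disconnection: C5–C6 and C1–C2 are made together in a Diels–Alder benzannulation, with loss of MeOH and of the silyl group. Ring A is the only ring formed; ring B is bought as phenylmagnesium bromide.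
4. Ynone: the C10'–ring B bond comes from a copper-catalysed Grignard coupling with 1,10-dibromodecane. The C1'–C6 bond comes from alkylation of dilithiated but-3-yn-2-ol, followed by MnO2 oxidation.
5. Diene: C-acylation of 1,1-dimethoxyethene with acetyl chloride, then O-silylation of the methyl ketone.

Key step: step 6

Remark: the target has no stereocentre. But-3-yn-2-ol is used as the racemate because its carbinol carbon becomes the acetyl carbonyl carbon.

## Route

Step 1
Reactants: 1 1,10-dibromodecane; 2 phenylmagnesium bromide
Product: 3 (10-bromodecyl)benzene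
Conditions: 1 (3 equiv), Li2CuCl4 (3 mol %), THF, 0 °C → rt, slow addition of 2; excess 1 removed by distillation
Reagents that add atoms: none
Why: Copper-catalysed Grignard–alkyl halide cross-coupling at a primary C–Br bond, in which the excess of symmetrical dibromide 1 suppresses the second substitution.

Step 2
Reactants: 3 (10-bromodecyl)benzene; 4 but-3-yn-2-ol (racemic)
Product: 6 14-phenyltetradec-3-yn-2-ol (racemic), via dilithiated but-3-yn-2-ol 5 (not isolated)
Conditions: 4 (1.5 equiv), n-BuLi (3.0 equiv), THF, −78 → 0 °C; then 3, DMPU, 0 °C → rt; H2O
Reagents that add atoms: none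
Why: Alkylation of an alkynol dianion, in which the acetylide carbon is far more nucleophilic than the lithium alkoxide and displaces the primary bromide by SN2; the carbinol centre stays racemic and is erased in step 3.

Step 3
Reactants: 6 14-phenyltetradec-3-yn-2-ol
Product: 7 14-phenyltetradec-3-yn-2-one
Conditions: activated MnO2 (15 equiv), CH2Cl2, rt
Reagents that add atoms: none
Why: MnO2 oxidation of a propargylic alcohol to the ynone under neutral conditions, which avoids base-induced isomerisation to an allenyl ketone and leaves the benzylic CH2 untouched.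

Step 4
Reactants: 8 1,1-dimethoxyethene; 9 acetyl chloride
Product: 10 4,4-dimethoxybut-3-en-2-one
Conditions: 8 (2.1 equiv), 9 (1 equiv), Et2O, 0 °C → reflux; distillation
Reagents that add atoms: none
Why: C-acylation of a ketene acetal, in which the nucleophilic CH2 of 8 attacks the acid chloride and a second equivalent of 8 takes up the HCl by collapsing to methyl acetate and chloromethane, so the acid-labile product never meets free acid.

Step 5
Reactants: 10 4,4-dimethoxybut-3-en-2-one
Product: 11 1,1-dimethoxy-3-(trimethylsilyloxy)buta-1,3-diene
Conditions: Me3SiCl, Et3N, ZnCl2 (cat.), toluene, 40 °C; filtration under N2, distillation under reduced pressure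
Reagents that add atoms: chlorotrimethylsilane, C[Si](C)(C)Cl
Why: Soft enolisation and O-silylation of a methyl ketone, the standard way to make 3-silyloxybutadienes from β-alkoxy enones; only the CH3 group carries enolisable hydrogens, so a single diene can form.

Step 6
Reactants: 11 1,1-dimethoxy-3-(trimethylsilyloxy)buta-1,3-diene; 7 14-phenyltetradec-3-yn-2-one
Product: 14 1-[4-hydroxy-2-methoxy-6-(10-phenyldecyl)phenyl]ethanone, via cyclohexa-1,4-diene ketal adduct 12 (not isolated), via aryl trimethylsilyl ether 13 (not isolated)
Conditions: 11 (2.5 equiv), toluene, 110 °C, sealed tube, Ar; then 1 M aq HCl, THF, rt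
Reagents that add atoms: none
Why: This is a thermal normal-electron-demand Diels–Alder reaction between the oxygen-rich diene 11 (HOMO) and ynone 7 (LUMO), and bond formation is strongly asynchronous, with C5–C6 (diene CH2 to the alkyne carbon β to the carbonyl) running ahead of C1–C2 (ketene-acetal carbon to the α-carbon). The closest known reaction type is the benzannulation of 1,1-dialkoxy-3-silyloxybutadienes with acetylenic esters and ketones, β-alkyl-substituted ones included, which gives 4-hydroxy-2-alkoxyaryl carbonyl compounds. Ring A is closed intermolecularly in a [4+2] mode through one six-membered transition state, four carbons (C2–C5) coming from 11 and two (C1, C6) from 7. Adduct 12 has a ketal at C2 and a CH2 at C5 across a 1,4-diene, so a 1,4-elimination of methanol driven by aromatisation gives 13, and dilute acid then cleaves the aryl O–Si bond to free the C4 phenol. No stereocentre is created, because C2 of 12 bears two identical methoxy groups and C5 bears two hydrogens. The only selectivity needed is regiochemical (methoxy next to acetyl, chain next to C5–H), and it is secured because all three oxygen donors of 11 push electron density onto its CH2 terminus while the acetyl group of 7 makes the chain-bearing alkyne carbon the electrophilic one.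

Step 7
Reactants: 14 1-[4-hydroxy-2-methoxy-6-(10-phenyldecyl)phenyl]ethanone
Product: 16 1-[2,4-dihydroxy-6-(10-phenyldecyl)phenyl]ethanone (target), via bis(dichloroboryl) aryl ether 15 (not isolated)
Conditions: BCl3 (3 equiv), CH2Cl2, −78 → 0 °C; then H2O
Reagents that add atoms: none
Why: Chelation-assisted aryl methyl ether cleavage, in which BCl3 is held between the acetyl oxygen and the neighbouring C2 methoxy oxygen while chloride removes the methyl group; a further equivalent is taken up by the free C4 phenol, and water hydrolyses both B–O bonds.

## Compound list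

1 | 1,10-dibromodecane | BrCCCCCCCCCCBr | starting material
2 | phenylmagnesium bromide | Br[Mg]c1ccccc1 | starting material
3 | (10-bromodecyl)benzene | BrCCCCCCCCCCc1ccccc1 | intermediate
4 | but-3-yn-2-ol (racemic) | CC(O)C#C | starting material
5 | dilithiated but-3-yn-2-ol (racemic, not isolated) | [Li]OC(C)C#C[Li] | intermediate
6 | 14-phenyltetradec-3-yn-2-ol (racemic) | CC(O)C#CCCCCCCCCCCc1ccccc1 | intermediate
7 | 14-phenyltetradec-3-yn-2-one | CC(=O)C#CCCCCCCCCCCc1ccccc1 | intermediate
8 | 1,1-dimethoxyethene | C=C(OC)OC | starting material
9 | acetyl chloride | CC(=O)Cl | starting material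
10 | 4,4-dimethoxybut-3-en-2-one | CC(=O)C=C(OC)OC | intermediate
11 | 1,1-dimethoxy-3-(trimethylsilyloxy)buta-1,3-diene | COC(OC)=CC(=C)O[Si](C)(C)C | intermediate
12 | 1-[6,6-dimethoxy-2-(10-phenyldecyl)-4-(trimethylsilyloxy)cyclohexa-1,4-dien-1-yl]ethanone (not isolated) | CC(=O)C1=C(CCCCCCCCCCc2ccccc2)CC(O[Si](C)(C)C)=CC1(OC)OC | intermediate
13 | 1-[2-methoxy-6-(10-phenyldecyl)-4-(trimethylsilyloxy)phenyl]ethanone (not isolated) | COc1cc(O[Si](C)(C)C)cc(CCCCCCCCCCc2ccccc2)c1C(C)=O | intermediate
14 | 1-[4-hydroxy-2-methoxy-6-(10-phenyldecyl)phenyl]ethanone | COc1cc(O)cc(CCCCCCCCCCc2ccccc2)c1C(C)=O | intermediate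
15 | 1-[2,4-bis(dichloroboryloxy)-6-(10-phenyldecyl)phenyl]ethanone (not isolated) | CC(=O)c1c(OB(Cl)Cl)cc(OB(Cl)Cl)cc1CCCCCCCCCCc1ccccc1 | intermediate
16 | 1-[2,4-dihydroxy-6-(10-phenyldecyl)phenyl]ethanone | CC(=O)c1c(O)cc(O)cc1CCCCCCCCCCc1ccccc1 | target

## Step count and risks

Total step count: 7.
Longest linear sequence: 5 steps (steps 1, 2, 3, 6, 7). The diene branch (steps 4 and 5) joins at step 6.

**Step 6.** The cycloaddition at the internal, β-alkylated alkyne may be too slow. Thermal decay of the diene, and its consumption by the methanol that is released, could then outpace ring formation. The fallback buys ring A instead of building it; it sets out from bromide 3 and comes back to the route at target 16. 1-Bromo-3,5-dimethoxybenzene and Mg in THF give 3,5-dimethoxyphenylmagnesium bromide F1. This is coupled with 3 under Li2CuCl4 catalysis to give 1,3-dimethoxy-5-(10-phenyldecyl)benzene F2. Friedel–Crafts acetylation with acetyl chloride 9 and SnCl4 in CH2Cl2 at low temperature should occur para to one methoxy group and ortho to the chain, since the dimethoxyarene is far more electron-rich than ring B. This gives 1-[2,4-dimethoxy-6-(10-phenyldecyl)phenyl]ethanone F3. BBr3 in CH2Cl2 then cleaves both methyl ethers through 1-[2,4-bis(dibromoboryloxy)-6-(10-phenyldecyl)phenyl]ethanone F4, which water hydrolyses to 16.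

**Step 4.** Three processes may erode the acylation: acid-triggered polymerisation of the ketene acetal, chloride-induced dealkylation of the oxocarbenium intermediate, and a second acylation. The fallback installs the two methoxy groups last; it sets out from acetyl chloride 9 and comes back at 10. AlCl3-mediated acylation of 1,1-dichloroethene with 9 in CH2Cl2 gives 4,4,4-trichlorobutan-2-one F5. This loses HCl on distillation to give 4,4-dichlorobut-3-en-2-one F6. Two successive addition–elimination reactions with NaOMe (2 equiv) in MeOH at 0 °C replace both vinylic chlorides and give 10.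

**Step 2.** Substitution at the long-chain bromide may be slow, with competing E2 elimination by the basic dianion and partial O-alkylation. The fallback builds the ynone from a terminal alkyne and needs no oxidation; it sets out from 3 and comes back at ynone 7. Bromide 3 and LiC≡CH·H2NCH2CH2NH2 (lithium acetylide–ethylenediamine complex) in DMSO give 12-phenyldodec-1-yne F7. n-BuLi in THF at −78 °C converts it into (12-phenyldodec-1-yn-1-yl)lithium F8. This is acylated with N-methoxy-N-methylacetamide (Weinreb ketone synthesis) and quenched cold with aqueous HCl to give 7.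

## Further compounds

F1 | step 6 | 3,5-dimethoxyphenylmagnesium bromide | COc1cc(OC)cc([Mg]Br)c1
F2 | step 6 | 1,3-dimethoxy-5-(10-phenyldecyl)benzene | COc1cc(OC)cc(CCCCCCCCCCc2ccccc2)c1
F3 | step 6 | 1-[2,4-dimethoxy-6-(10-phenyldecyl)phenyl]ethanone | COc1cc(OC)cc(CCCCCCCCCCc2ccccc2)c1C(C)=O
F4 | step 6 | 1-[2,4-bis(dibromoboryloxy)-6-(10-phenyldecyl)phenyl]ethanone | CC(=O)c1c(OB(Br)Br)cc(OB(Br)Br)cc1CCCCCCCCCCc1ccccc1
F5 | step 4 | 4,4,4-trichlorobutan-2-one | CC(=O)CC(Cl)(Cl)Cl
F6 | step 4 | 4,4-dichlorobut-3-en-2-one | CC(=O)C=C(Cl)Cl
F7 | step 2 | 12-phenyldodec-1-yne | C#CCCCCCCCCCCc1ccccc1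
F8 | step 2 | (12-phenyldodec-1-yn-1-yl)lithium | [Li]C#CCCCCCCCCCCc1ccccc1
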